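## Retrosynthetic overview
1. Target lactol ⇒ flat, achiral isocoumarin ester + H2O. A last-step face-selective hydration makes the C3–OH bond and the C4–H stereocentre. C3 then settles thermodynamically, with the anomeric OH axial and trans to the pseudo-axial 4-methyl.
2. Isocoumarin ester ⇒ CH2–O ester bond. A protecting-group-free Mitsunobu reaction joins the east 3-(hydroxymethyl)isocoumarin to the west 2,4-dihydroxy-3,5,6-trimethylbenzoic acid.
3. East pyranone ring ⇒ carboxylate-directed C–H/O–H annulation of 2-hydroxy-4-methoxy-5-methylbenzoic acid with but-2-yn-1-ol. The phenol C–O bond ⇒ ortho C–H hydroxylation of 4-methoxy-3-methylbenzoic acid, which also blocks the easier ortho site.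
4. West acid ⇒ methyl atratate by C5 formylation, hydrogenolysis to methyl, and hydrolysis of the hindered ester.
5. Ring order: both benzene rings are bought. The only ring made is the pyranone (step 2), which becomes the lactol ring in step 7.

Assumption: the west acid is not counted as a cheap stock chemical and is therefore made, and because the sense of induction of the new catalyst cannot be predicted, the antipode that protonates the C4 Re face is meant, to be checked against the rotation and ECD of the natural product.

## Route

Step 1
Reactants: 1 4-methoxy-3-methylbenzoic acid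
Product: 2 2-hydroxy-4-methoxy-5-methylbenzoic acid
Conditions: Pd(OAc)2 (10 mol %), KOAc (2 equiv), O2 (5 atm), DMA, 115 °C, 15 h; acidic work-up
Reagents that add atoms: dioxygen, O=O
Why: Carboxylate-directed palladium-catalysed ortho C–H hydroxylation, in which the potassium carboxylate steers divalent palladium into the unhindered C6–H (C2–H is flanked by the methyl group), O2 supplies the oxygen, and the new phenol leaves only the hindered ortho C–H free for step 2; no stereocentre is formed.

Step 2
Reactants: 2 2-hydroxy-4-methoxy-5-methylbenzoic acid; 3 but-2-yn-1-ol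
Product: 4 8-hydroxy-3-(hydroxymethyl)-6-methoxy-4,5-dimethyl-1H-isochromen-1-one
Conditions: [Cp*IrCl2]2 (2.5 mol %), AgOAc (2.2 equiv), MeOH, 60 °C, 16 h
Reagents that add atoms: none
Why: Carboxylate-directed oxidative C–H/O–H alkyne annulation (Miura–Satoh-type isocoumarin synthesis) at trivalent iridium, in which the only free ortho C–H is metalated, the aryl group adds to the smaller methyl-bearing alkyne carbon while the hydroxyl group holds the CH2OH-bearing carbon on the metal, and C–O reductive elimination with AgOAc as terminal oxidant closes the pyranone with CH2OH at C3 and CH3 at C4; free ortho-phenols are tolerated in this reaction class and no stereocentre is formed.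

Step 3
Reactants: 5 methyl 2,4-dihydroxy-3,6-dimethylbenzoate (methyl atratate)
Product: 6 methyl 5-formyl-2,4-dihydroxy-3,6-dimethylbenzoate
Conditions: Cl2CHOMe (1.3 equiv), TiCl4 (2.5 equiv), CH2Cl2, −10 °C to rt, 3 h; then ice/1 M HCl
Reagents that add atoms: dichloromethyl methyl ether, COC(Cl)Cl; water, O
Why: Rieche formylation of an electron-rich phenol, where C5 is the only unsubstituted ring position and is activated by the ortho 4-OH and the para 2-OH, so the regiochemistry is unambiguous; no stereocentre is formed.

Step 4
Reactants: 6 methyl 5-formyl-2,4-dihydroxy-3,6-dimethylbenzoate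
Product: 8 methyl 2,4-dihydroxy-3,5,6-trimethylbenzoate, via benzylic alcohol 7 (not isolated)
Conditions: H2 (3 atm), 10% Pd/C, AcOH, conc. HCl (cat.), rt, 12 h
Reagents that add atoms: none
Why: Catalytic hydrogenation followed by hydrogenolysis, in which the aldehyde is reduced to 7 and its ortho/para-hydroxy-activated benzylic C–O bond is cleaved under the same acidic conditions, while ester and phenols are inert; no stereocentre is formed.

Step 5
Reactants: 8 methyl 2,4-dihydroxy-3,5,6-trimethylbenzoate
Product: 10 2,4-dihydroxy-3,5,6-trimethylbenzoic acid, via aroyl cation 9 (not isolated)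
Conditions: conc. H2SO4, 0 °C to rt, 2 h; poured onto ice
Reagents that add atoms: water, O
Why: Acylium-type (A-AC-1) hydrolysis typical of di-ortho-substituted benzoates, in which the hindered electron-rich ester ionises to 9 in cold sulfuric acid and is captured by water on quenching, which avoids the hot alkali that decarboxylates resorcylic acids, and the fully substituted ring cannot be sulfonated; no stereocentre is formed.

Step 6
Reactants: 4 8-hydroxy-3-(hydroxymethyl)-6-methoxy-4,5-dimethyl-1H-isochromen-1-one; 10 2,4-dihydroxy-3,5,6-trimethylbenzoic acid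
Product: 11 (8-hydroxy-6-methoxy-4,5-dimethyl-1-oxo-1H-isochromen-3-yl)methyl 2,4-dihydroxy-3,5,6-trimethylbenzoate
Conditions: PPh3 (1.3 equiv), DIAD (1.3 equiv, added last), THF–toluene, 0 °C to rt, 6 h
Reagents that add atoms: none
Why: Mitsunobu esterification, in which the carboxylic acid (pKa about 3) is the only pronucleophile acidic enough to react, and SN2 attack of its carboxylate oxygen on the activated primary CH2 is insensitive to the di-ortho hindrance that blocks acyl-transfer esterification; unprotected resorcylic acids and hydrogen-bonded peri-phenols are known to survive, and no stereocentre is formed.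

Step 7
Reactants: 11 (8-hydroxy-6-methoxy-4,5-dimethyl-1-oxo-1H-isochromen-3-yl)methyl 2,4-dihydroxy-3,5,6-trimethylbenzoate
Product: 13 [(3R,4S)-3,8-dihydroxy-6-methoxy-4,5-dimethyl-1-oxo-3,4-dihydro-1H-isochromen-3-yl]methyl 2,4-dihydroxy-3,5,6-trimethylbenzoate, via C4-protonated oxocarbenium ion 12 (not isolated)
Conditions: imidodiphosphorimidate (IDPi) Brønsted acid built from two 3,3'-bis[3,5-bis(trifluoromethyl)phenyl]-BINOL units with N-triflyl groups on both phosphorus atoms (5 mol %, the enantiomer that delivers 4S), H2O (3 equiv), CPME–CH2Cl2 1:1 (0.03 M), −10 °C, 48 h; pH 7 buffer, acid-washed silica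
Reagents that add atoms: water, O
Why: Proposed new method: catalytic asymmetric hydration of an isocoumarin C3=C4 bond, in which the confined strong chiral acid delivers its proton to the Re face of C4 (the nucleophilic β-carbon of the enol ester, made more basic because pyramidalisation relieves the 4-Me/5-Me peri strain of flat 11), the resulting cation 12 is stabilised by the ring oxygen and the neighbouring ester carbonyl and stays paired with the chiral anion, whose basic P=N–SO2CF3 site positions water for C3–O bond formation, so C4 becomes S under catalyst control while C3 equilibrates by ring–chain tautomerism and settles as R (anomerically favoured axial OH, trans to the 4-methyl that stands pseudo-axial to avoid the 5-methyl, bulky CH2O-acyl equatorial); the closest known reaction types are chiral Brønsted-acid enantioselective protonation of silyl enol ethers, IDPi-catalysed asymmetric hydroalkoxylation and hydrolactonisation of alkenes, and enzyme-mediated enantioface-differentiating hydrolysis of enol esters, none of which has been shown on an enol lactone with water as nucleophile.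

## Compound list
1 | 4-methoxy-3-methylbenzoic acid | COc1ccc(C(=O)O)cc1C | starting material
2 | 2-hydroxy-4-methoxy-5-methylbenzoic acid | COc1cc(O)c(C(=O)O)cc1C | intermediate
3 | but-2-yn-1-ol | CC#CCO | starting material
4 | 8-hydroxy-3-(hydroxymethyl)-6-methoxy-4,5-dimethyl-1H-isochromen-1-one | COc1cc(O)c2c(c1C)C(C)=C(CO)OC2=O | intermediate
5 | methyl 2,4-dihydroxy-3,6-dimethylbenzoate (methyl atratate) | COC(=O)c1c(C)cc(O)c(C)c1O | starting material
6 | methyl 5-formyl-2,4-dihydroxy-3,6-dimethylbenzoate | COC(=O)c1c(C)c(C=O)c(O)c(C)c1O | intermediate
7 | methyl 2,4-dihydroxy-5-(hydroxymethyl)-3,6-dimethylbenzoate | COC(=O)c1c(C)c(CO)c(O)c(C)c1O | intermediate (not isolated)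
8 | methyl 2,4-dihydroxy-3,5,6-trimethylbenzoate | COC(=O)c1c(C)c(C)c(O)c(C)c1O | intermediate
9 | 2,4-dihydroxy-3,5,6-trimethylbenzoyl (aroyl) cation | [O+]#Cc1c(C)c(C)c(O)c(C)c1O | intermediate (not isolated)
10 | 2,4-dihydroxy-3,5,6-trimethylbenzoic acid | O=C(O)c1c(C)c(C)c(O)c(C)c1O | intermediate
11 | (8-hydroxy-6-methoxy-4,5-dimethyl-1-oxo-1H-isochromen-3-yl)methyl 2,4-dihydroxy-3,5,6-trimethylbenzoate | COc1cc(O)c2c(c1C)C(C)=C(COC(=O)c1c(C)c(C)c(O)c(C)c1O)OC2=O | intermediate
12 | (4S)-C4-protonated oxocarbenium ion of 11 (ion pair with the catalyst anion) | COc1cc(O)c2c(c1C)[C@H](C)C(COC(=O)c1c(C)c(C)c(O)c(C)c1O)=[O+]C2=O | intermediate (not isolated)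
13 | [(3R,4S)-3,8-dihydroxy-6-methoxy-4,5-dimethyl-1-oxo-3,4-dihydro-1H-isochromen-3-yl]methyl 2,4-dihydroxy-3,5,6-trimethylbenzoate | COc1cc(O)c2c(c1C)[C@H](C)[C@](O)(COC(=O)c1c(C)c(C)c(O)c(C)c1O)OC2=O | target

## Step count and risks
Total steps: 7. Longest linear sequence: 5 (5 → 6 → 8 → 10 → 11 → 13). The east branch, 1 → 2 → 4, joins at step 6.

**Step 7 (the new step).**
- Water may level the catalyst acidity below what an enol ester needs.
- The large substrate may not fit the confined pocket.
- Slow reversal through 12 would erode the ee.

Fallback with known chemistry: setting out from 11, hydrate without a chiral catalyst (TFA–H2O–1,4-dioxane 1:1:4, 40 °C). This is ordinary acid-catalysed enol-ester hydrolysis followed by ring–chain closure. It can be forced, since no selectivity is at stake. The product is the racemic trans-lactol, that is 13 together with its mirror image [(3S,4R)-3,8-dihydroxy-6-methoxy-4,5-dimethyl-1-oxo-3,4-dihydro-1H-isochromen-3-yl]methyl 2,4-dihydroxy-3,5,6-trimethylbenzoate F1. Preparative SFC on an immobilised amylose tris(3,5-dimethylphenylcarbamate) phase separates the two and comes back to the route at 13. F1 is dehydrated back to 11 (TsOH·H2O cat., toluene, Dean–Stark) and recycled.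

**Step 2.**
- The C–H bond is flanked by a methyl group, and the product carries 4-Me/5-Me peri strain.
- The alkynol can give the regioisomer.
- The alkynol can lose hydroxide from the alkenyl-metal stage to give an allene.

Fallback: put the oxygen in after the ring is made. Setting out from 2, the same annulation with symmetrical but-2-yne (sealed tube) removes both alkynol problems. It gives 8-hydroxy-6-methoxy-3,4,5-trimethyl-1H-isochromen-1-one F2. Riley oxidation (SeO2, 1,4-dioxane, 80 °C) follows, in which selenium attacks the enol-ester β-carbon C4 and the oxygen is transposed onto the 3-methyl group. This gives 8-hydroxy-6-methoxy-4,5-dimethyl-1-oxo-1H-isochromene-3-carbaldehyde F3. Luche reduction (NaBH4, CeCl3·7H2O, MeOH, −20 °C) comes back to the route at 4.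

**Step 1.**
- The electron-rich salicylic acid product may be over-oxidised at 115 °C under O2.
- It may also decarboxylate under the same conditions.

Fallback: stoichiometric directed ortho-metalation in place of catalytic C–H oxidation. Setting out from 1, s-BuLi/TMEDA (2.2 equiv each, THF, −78 °C) deprotonates ortho to the lithium carboxylate at the unhindered site. This gives lithium 2-lithio-4-methoxy-5-methylbenzoate F4. It is borylated in the same flask with B(OMe)3 and hydrolysed on acidic work-up to 2-borono-4-methoxy-5-methylbenzoic acid F5. Oxidation with H2O2/NaOH (0 °C) and acidification comes back to the route at 2.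

## Further compounds
F1 | step 7 | [(3S,4R)-3,8-dihydroxy-6-methoxy-4,5-dimethyl-1-oxo-3,4-dihydro-1H-isochromen-3-yl]methyl 2,4-dihydroxy-3,5,6-trimethylbenzoate | COc1cc(O)c2c(c1C)[C@@H](C)[C@@](O)(COC(=O)c1c(C)c(C)c(O)c(C)c1O)OC2=O
F2 | step 2 | 8-hydroxy-6-methoxy-3,4,5-trimethyl-1H-isochromen-1-one | COc1cc(O)c2c(c1C)C(C)=C(C)OC2=O
F3 | step 2 | 8-hydroxy-6-methoxy-4,5-dimethyl-1-oxo-1H-isochromene-3-carbaldehyde | COc1cc(O)c2c(c1C)C(C)=C(C=O)OC2=O
F4 | step 1 | lithium 2-lithio-4-methoxy-5-methylbenzoate | [Li]c1cc(OC)c(C)cc1C(=O)O[Li]
F5 | step 1 | 2-borono-4-methoxy-5-methylbenzoic acid | COc1cc(B(O)O)c(C(=O)O)cc1C
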